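**Strategy.** The flavanone is cut at O1–C2 and C3–C4 of ring C. These two bonds flank C2–C3, the two carbons of a ring B styrene, while O1, C8a, C4a and C4 of ring A make up a four-atom heterodiene, an ortho-quinone methide. In one operation a chiral Brønsted acid turns the ring A salicylaldehyde and trimethyl orthoformate into a methoxy quinone methide and adds the styrene, closing ring C, setting C2 (S) and leaving C4 oxygenated for later oxidation to the ketone. The precursors are a 3-prenyl-4,6-bis(MOM) salicylaldehyde with one free phenol and a MOM-protected 2-methoxy-5-(1,1-dimethylallyl)styrene; hydrolysis, oxidation and MOM removal finish the synthesis.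

Key step: step 9

Assumption: the sense of induction of the chiral acid cannot be assigned in advance, so the catalyst enantiomer is chosen to deliver 17.

**Route**

Step 1
Reactants: 1 phloroglucinol
Product: 2 3,5-bis(methoxymethoxy)phenol
Conditions: MOMCl (2.0 equiv), i-Pr2NEt (2.2 equiv), DMF, 0 °C → rt; chromatography
Reagents that add atoms: chloromethyl methyl ether (MOMCl), COCCl
Why: Williamson-type O-alkylation with two equivalents of the chloromethyl ether should give the bis-ether as the main component of a statistical mixture, and because the triol is threefold symmetric each mono-, bis- and tris-ether is a single regioisomer, so chromatography alone secures 2.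

Step 2
Reactants: 2 3,5-bis(methoxymethoxy)phenol; 3 3-chloro-3-methylbut-1-yne
Product: 4 1,3-bis(methoxymethoxy)-5-[(2-methylbut-3-yn-2-yl)oxy]benzene
Conditions: CuCl2·2H2O (1 mol %), DBU, MeCN, 0 °C
Reagents that add atoms: none
Why: Copper-catalysed O-propargylation of a phenol with a tertiary propargylic chloride, in which a copper acetylide ionises the chloride and the phenoxide is captured at the tertiary carbon, is a standard entry to aryl 1,1-dimethylpropargyl ethers and tolerates MOM acetals.

Step 3
Reactants: 4 1,3-bis(methoxymethoxy)-5-[(2-methylbut-3-yn-2-yl)oxy]benzene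
Product: 6 3,5-bis(methoxymethoxy)-2-(3-methylbut-2-en-1-yl)phenol, via 1,1-dimethylallyl aryl ether 5 (not isolated)
Conditions: H2 (1 atm), Pd/CaCO3 poisoned with Pb(OAc)2 (Lindlar catalyst), quinoline, toluene, rt; filter; filtrate 110 °C
Reagents that add atoms: none
Why: Lindlar semihydrogenation stops at the alkene, and the resulting aryl 1,1-dimethylallyl ether should undergo an aromatic Claisen rearrangement on warming that delivers the allyl unit with inversion as a linear prenyl group to an ortho carbon, the two ortho carbons being equivalent by symmetry.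

Step 4
Reactants: 6 3,5-bis(methoxymethoxy)-2-(3-methylbut-2-en-1-yl)phenol
Product: 7 2-hydroxy-4,6-bis(methoxymethoxy)-3-(3-methylbut-2-en-1-yl)benzaldehyde
Conditions: MgCl2, Et3N, (CH2O)n, MeCN, reflux; aq. NH4Cl work-up
Reagents that add atoms: paraformaldehyde (as formaldehyde), C=O
Why: In the Casnati–Skattebøl ortho-formylation the magnesium phenoxide directs formaldehyde to the only free ortho position and a second formaldehyde takes up hydride, so the aldehyde should enter next to the free hydroxyl and not between the two MOM ethers, while the basic medium leaves the MOM groups and the prenyl chain untouched.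

Step 5
Reactants: 8 4-hydroxy-2-methoxybenzaldehyde; 9 prenyl bromide
Product: 10 2-methoxy-4-[(3-methylbut-2-en-1-yl)oxy]benzaldehyde
Conditions: K2CO3, acetone, reflux
Reagents that add atoms: none
Why: Williamson ether synthesis on the acidic para-formyl phenoxide with a primary allylic bromide should give the O-prenyl ether by SN2 substitution.

Step 6
Reactants: 10 2-methoxy-4-[(3-methylbut-2-en-1-yl)oxy]benzaldehyde
Product: 11 4-hydroxy-2-methoxy-5-(2-methylbut-3-en-2-yl)benzaldehyde
Conditions: EtOH/H2O (4:1), 130 °C, sealed vessel
Reagents that add atoms: none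
Why: The water-accelerated aromatic Claisen rearrangement should transfer the allyl unit with inversion to C5, the less hindered ortho position, while the formyl group blocks the para position and so rules out a following Cope shift.

Step 7
Reactants: 11 4-hydroxy-2-methoxy-5-(2-methylbut-3-en-2-yl)benzaldehyde
Product: 12 2-methoxy-4-(methoxymethoxy)-5-(2-methylbut-3-en-2-yl)benzaldehyde
Conditions: MOMCl, i-Pr2NEt, CH2Cl2, 0 °C → rt
Reagents that add atoms: chloromethyl methyl ether (MOMCl), COCCl
Why: O-alkylation of the phenoxide with the small, reactive chloromethyl ether (MOM protection) should proceed despite the neighbouring quaternary carbon and puts the same protecting group on ring B as on ring A, so that one final operation removes all three.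

Step 8
Reactants: 12 2-methoxy-4-(methoxymethoxy)-5-(2-methylbut-3-en-2-yl)benzaldehyde
Product: 13 1-ethenyl-2-methoxy-4-(methoxymethoxy)-5-(2-methylbut-3-en-2-yl)benzene
Conditions: Ph3PCH3Br, KOtBu, THF, 0 °C → rt
Reagents that add atoms: methyltriphenylphosphonium bromide, C[P+](c1ccccc1)(c1ccccc1)c1ccccc1.[Br-]
Why: Wittig methylenation of a non-enolisable aryl aldehyde under basic conditions should give the styrene without touching the MOM acetal or the 1,1-dimethylallyl group.

Step 9
Reactants: 7 2-hydroxy-4,6-bis(methoxymethoxy)-3-(3-methylbut-2-en-1-yl)benzaldehyde; 13 1-ethenyl-2-methoxy-4-(methoxymethoxy)-5-(2-methylbut-3-en-2-yl)benzene; 14 trimethyl orthoformate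
Product: 17 (2S,4S)-4-methoxy-2-[2-methoxy-4-(methoxymethoxy)-5-(2-methylbut-3-en-2-yl)phenyl]-5,7-bis(methoxymethoxy)-8-(3-methylbut-2-en-1-yl)chromane (2,4-cis), via dimethyl acetal 15 (not isolated), via methoxy ortho-quinone methide 16 (not isolated)
Conditions: 3,3'-bis(2,4,6-triisopropylphenyl)-1,1'-binaphthyl-2,2'-diyl N-triflylphosphoramide (10 mol %, in the antipode that leads to the 2S series), 13 (1.5 equiv), 14 (2 equiv), 4 Å MS, toluene, −40 → −20 °C; Et3N quench
Reagents that add atoms: none
Why: Proposed new method: the acid and orthoformate 14 convert aldehyde 7 into acetal 15, which loses methanol to the methoxy ortho-quinone methide 16 (in its polar form a phenol-tethered oxocarbenium ion) held by the chiral phosphoramide anion through a hydrogen bond; the terminal carbon of styrene 13 attacks the methide carbon (future C4) and the ring A oxygen closes on the benzylic carbon (future C2) in a concerted, asynchronous inverse-demand hetero-Diels–Alder reaction that rearomatises ring A. The closest known reaction types are the achiral acid-catalysed coupling of salicylaldehydes, trimethyl orthoformate and styrenes to 2,4-cis-4-methoxy-2-arylchromans and the chiral N-triflylphosphoramide-catalysed cycloaddition of styrenes with ortho-quinone methides made from ortho-hydroxybenzyl alcohols; new here is enantiocontrol over an acetal-derived alkoxy quinone methide. Ring C is closed by an intermolecular [4+2] cycloaddition that forms O1–C2 and C3–C4 together, so no tethered cyclisation mode is involved. C2 (S) is to be set by the catalyst, whose 3,3'-aryl groups shield one face of the ion-paired heterodiene, and C4 by the endo approach of the ring B aryl group, which should give the 2,4-cis isomer and is erased in step 11 in any case. The step needs regioselectivity (aryl at C2), secured by the benzylic cation stabilisation that the 2-methoxy and 4-MOM-oxy groups give the styrene, chemoselectivity for the styrene over the prenyl and 1,1-dimethylallyl alkenes, secured because only the styrene is conjugated to a donor ring, and a single heterodiene, secured by the one free phenol of 7. Low temperature should keep the MOM acetals intact and the C2–O1 bond of the product un-ionised.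

Step 10
Reactants: 17 (2S,4S)-4-methoxyflavan tris(MOM) ether
Product: 18 (2S)-2-[2-methoxy-4-(methoxymethoxy)-5-(2-methylbut-3-en-2-yl)phenyl]-5,7-bis(methoxymethoxy)-8-(3-methylbut-2-en-1-yl)chroman-4-ol (mixture of C4 epimers)
Conditions: PPTS (10 mol %), THF/H2O (4:1), rt
Reagents that add atoms: water, O
Why: The C4 methyl ether is a 2,4,6-trioxygenated benzylic ether that should ionise under very mild acid and be captured by water (SN1 solvolysis), conditions under which the aryl MOM acetals and the less easily ionised C2–O1 bond are not affected, and the C4 epimer mixture is irrelevant because C4 becomes a carbonyl carbon next.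

Step 11
Reactants: 18 (2S)-flavan-4-ol tris(MOM) ether
Product: 19 (2S)-2-[2-methoxy-4-(methoxymethoxy)-5-(2-methylbut-3-en-2-yl)phenyl]-5,7-bis(methoxymethoxy)-8-(3-methylbut-2-en-1-yl)chroman-4-one
Conditions: Dess–Martin periodinane, NaHCO3, CH2Cl2, 0 °C → rt
Reagents that add atoms: none
Why: Dess–Martin oxidation of the secondary benzylic alcohol under bicarbonate buffering should give the ketone without acid exposure, without attack on the alkenes or electron-rich rings, and without strong base that could open ring C and epimerise C2.

Step 12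
Reactants: 19 (2S)-flavanone tris(MOM) ether
Product: 20 (2S)-5,7-dihydroxy-2-[4-hydroxy-2-methoxy-5-(2-methylbut-3-en-2-yl)phenyl]-8-(3-methylbut-2-en-1-yl)chroman-4-one (CNP0308136.1)
Conditions: 3 M aq. HCl/MeOH (1:4), 40 °C, short reaction time
Reagents that add atoms: none
Why: Acid-catalysed methanolysis of the three aryl MOM acetals (transacetalisation to dimethoxymethane) is the usual final step for prenylated flavanones, and at moderate temperature and short reaction time the alkenes and the C2 stereocentre should survive.

**Compound list**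

1 | phloroglucinol (benzene-1,3,5-triol) | Oc1cc(O)cc(O)c1 | starting material
2 | 3,5-bis(methoxymethoxy)phenol | COCOc1cc(O)cc(OCOC)c1 | intermediate
3 | 3-chloro-3-methylbut-1-yne | C#CC(C)(C)Cl | starting material
4 | 1,3-bis(methoxymethoxy)-5-[(2-methylbut-3-yn-2-yl)oxy]benzene | C#CC(C)(C)Oc1cc(OCOC)cc(OCOC)c1 | intermediate
5 | 1,3-bis(methoxymethoxy)-5-[(2-methylbut-3-en-2-yl)oxy]benzene | C=CC(C)(C)Oc1cc(OCOC)cc(OCOC)c1 | intermediate (not isolated)
6 | 3,5-bis(methoxymethoxy)-2-(3-methylbut-2-en-1-yl)phenol | CC(C)=CCc1c(O)cc(OCOC)cc1OCOC | intermediate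
7 | 2-hydroxy-4,6-bis(methoxymethoxy)-3-(3-methylbut-2-en-1-yl)benzaldehyde | O=Cc1c(O)c(CC=C(C)C)c(OCOC)cc1OCOC | intermediate
8 | 4-hydroxy-2-methoxybenzaldehyde | COc1cc(O)ccc1C=O | starting material
9 | prenyl bromide (1-bromo-3-methylbut-2-ene) | CC(C)=CCBr | starting material
10 | 2-methoxy-4-[(3-methylbut-2-en-1-yl)oxy]benzaldehyde | COc1cc(OCC=C(C)C)ccc1C=O | intermediate
11 | 4-hydroxy-2-methoxy-5-(2-methylbut-3-en-2-yl)benzaldehyde | C=CC(C)(C)c1cc(C=O)c(OC)cc1O | intermediate
12 | 2-methoxy-4-(methoxymethoxy)-5-(2-methylbut-3-en-2-yl)benzaldehyde | C=CC(C)(C)c1cc(C=O)c(OC)cc1OCOC | intermediate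
13 | 1-ethenyl-2-methoxy-4-(methoxymethoxy)-5-(2-methylbut-3-en-2-yl)benzene | C=Cc1cc(C(C)(C)C=C)c(OCOC)cc1OC | intermediate
14 | trimethyl orthoformate | COC(OC)OC | starting material
15 | 2-(dimethoxymethyl)-3,5-bis(methoxymethoxy)-6-(3-methylbut-2-en-1-yl)phenol | COC(OC)c1c(O)c(CC=C(C)C)c(OCOC)cc1OCOC | intermediate (not isolated)
16 | 6-(methoxymethylidene)-3,5-bis(methoxymethoxy)-2-(3-methylbut-2-en-1-yl)cyclohexa-2,4-dien-1-one (alkene geometry not defined) | COC=C1C(=O)C(CC=C(C)C)=C(OCOC)C=C1OCOC | intermediate (not isolated)
17 | (2S,4S)-4-methoxy-2-[2-methoxy-4-(methoxymethoxy)-5-(2-methylbut-3-en-2-yl)phenyl]-5,7-bis(methoxymethoxy)-8-(3-methylbut-2-en-1-yl)chromane (2,4-cis) | C=CC(C)(C)c1cc([C@@H]2C[C@H](OC)c3c(OCOC)cc(OCOC)c(CC=C(C)C)c3O2)c(OC)cc1OCOC | intermediate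
18 | (2S)-2-[2-methoxy-4-(methoxymethoxy)-5-(2-methylbut-3-en-2-yl)phenyl]-5,7-bis(methoxymethoxy)-8-(3-methylbut-2-en-1-yl)chroman-4-ol (C4 epimers) | C=CC(C)(C)c1cc([C@@H]2CC(O)c3c(OCOC)cc(OCOC)c(CC=C(C)C)c3O2)c(OC)cc1OCOC | intermediate
19 | (2S)-2-[2-methoxy-4-(methoxymethoxy)-5-(2-methylbut-3-en-2-yl)phenyl]-5,7-bis(methoxymethoxy)-8-(3-methylbut-2-en-1-yl)chroman-4-one | C=CC(C)(C)c1cc([C@@H]2CC(=O)c3c(OCOC)cc(OCOC)c(CC=C(C)C)c3O2)c(OC)cc1OCOC | intermediate
20 | (2S)-5,7-dihydroxy-2-[4-hydroxy-2-methoxy-5-(2-methylbut-3-en-2-yl)phenyl]-8-(3-methylbut-2-en-1-yl)chroman-4-one | C=CC(C)(C)c1cc([C@@H]2CC(=O)c3c(O)cc(O)c(CC=C(C)C)c3O2)c(OC)cc1O | target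

**Step count and risk**

Total step count: 12.
Longest linear sequence: 8 steps (steps 1–4 or 5–8, then 9–12).

Steps most likely to fail:

Step 9 (proposed new method). Facial discrimination may be weak, because the styrene has no hydrogen-bond donor to anchor it to the catalyst, and acid-induced oligomerisation of the electron-rich styrene may starve the cycloaddition. The fallback uses known chemistry, sets out from 7, 13 and 14 and comes back at 19. The three components are combined with an achiral acid (diphenyl phosphate, 10 mol %, CH2Cl2, 0 °C), the established racemic form of the cycloaddition, to give racemic 2,4-cis-4-methoxyflavan tris(MOM) ether F1. Hydrolysis as in step 10 then gives racemic flavan-4-ol tris(MOM) ether F2, and Dess–Martin oxidation as in step 11 gives racemic flavanone tris(MOM) ether F3. The ketone is resolved kinetically by asymmetric transfer hydrogenation (RuCl(p-cymene)[(R,R)-TsDPEN], HCO2H/Et3N, EtOAc, rt, stopped near half conversion). The (2R)-ketone is expected to be reduced faster, to the (2R,4R)-cis-flavan-4-ol tris(MOM) ether F4, leaving the (2S)-ketone 19, which is separated by chromatography and taken into step 12.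

Step 10. After ionisation at C4 the cation may lose the C3 proton (elimination to the flav-3-ene) or be captured by ring A of a second molecule (Friedel–Crafts oligomerisation) faster than by water. The fallback sets out from 17 and comes back at 19, raising the oxidation level without a solvolysis step. DDQ (1.5–2 equiv) in CH2Cl2/pH 7 phosphate buffer at 0 °C abstracts hydride from C4, and the methoxy-stabilised cation is hydrolysed in the flask to ketone 19 with loss of methanol; proton loss from that cation gives an enol ether that hydrolyses to the same ketone. This fallback makes no compound outside the list (F0).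

Step 12. The protic acid may epimerise C2 through reversible opening of ring C, which the donor-substituted ring B assists, and may cyclise the phenols onto the prenyl or 1,1-dimethylallyl alkenes. The fallback sets out from 19 and comes back at 20, replacing acidolysis by silyl transfer under amine buffering. TMSOTf and 2,2'-bipyridyl (MeCN, 0 °C) convert the three aryl MOM ethers into the flavanone tris(trimethylsilyl) ether F5, and water added on work-up cleaves the aryl silyl ethers under near-neutral conditions to give 20.

**Further compounds**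

F1 | step 9 | racemic 2,4-cis-4-methoxy-2-[2-methoxy-4-(methoxymethoxy)-5-(2-methylbut-3-en-2-yl)phenyl]-5,7-bis(methoxymethoxy)-8-(3-methylbut-2-en-1-yl)chromane | C=CC(C)(C)c1cc(C2CC(OC)c3c(OCOC)cc(OCOC)c(CC=C(C)C)c3O2)c(OC)cc1OCOC
F2 | step 9 | racemic 2-[2-methoxy-4-(methoxymethoxy)-5-(2-methylbut-3-en-2-yl)phenyl]-5,7-bis(methoxymethoxy)-8-(3-methylbut-2-en-1-yl)chroman-4-ol | C=CC(C)(C)c1cc(C2CC(O)c3c(OCOC)cc(OCOC)c(CC=C(C)C)c3O2)c(OC)cc1OCOC
F3 | step 9 | racemic 2-[2-methoxy-4-(methoxymethoxy)-5-(2-methylbut-3-en-2-yl)phenyl]-5,7-bis(methoxymethoxy)-8-(3-methylbut-2-en-1-yl)chroman-4-one | C=CC(C)(C)c1cc(C2CC(=O)c3c(OCOC)cc(OCOC)c(CC=C(C)C)c3O2)c(OC)cc1OCOC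
F4 | step 9 | (2R,4R)-2-[2-methoxy-4-(methoxymethoxy)-5-(2-methylbut-3-en-2-yl)phenyl]-5,7-bis(methoxymethoxy)-8-(3-methylbut-2-en-1-yl)chroman-4-ol | C=CC(C)(C)c1cc([C@H]2C[C@@H](O)c3c(OCOC)cc(OCOC)c(CC=C(C)C)c3O2)c(OC)cc1OCOC
F0 | step 10 | none | none
F5 | step 12 | (2S)-2-[2-methoxy-5-(2-methylbut-3-en-2-yl)-4-(trimethylsilyloxy)phenyl]-8-(3-methylbut-2-en-1-yl)-5,7-bis(trimethylsilyloxy)chroman-4-one | C=CC(C)(C)c1cc([C@@H]2CC(=O)c3c(O[Si](C)(C)C)cc(O[Si](C)(C)C)c(CC=C(C)C)c3O2)c(OC)cc1O[Si](C)(C)C
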